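**Retrosynthetic overview**
1. Target ⇐ its tri-O-benzyl ether; global debenzylation is the last step and the pyranone OH is carried free.
2. Ring D (4-hydroxy-2-pyranone) ⇐ thermal acylketene lactonisation of a β-keto dioxinone ⇐ Claisen acylation of the 2,2,6-trimethyl-1,3-dioxin-4-one dienolate by the acyl imidazolide of a flavone acetic acid.
3. Ring B–ring C bond (aryl–C2 of the flavone) ⇐ proposed carboxylate-directed dehydrogenative C–H/C–H coupling of 3,5-bis(benzyloxy)phenylacetic acid with 7-(benzyloxy)-5-methylchromone.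
4. Ring C (chromone pyranone) ⇐ enaminone cyclisation of O-benzyl orcacetophenone ⇐ orcinol (ring A); ring B acid ⇐ methyl 3,5-dihydroxyphenylacetate.
5. Ring order: rings A and B are bought as arenes; ring C is closed first, then the B–C bond is made, and ring D is closed last.

Assumption: the target has no stereocentre and its aryl–chromone axis rotates freely, so it is one achiral compound and no stereocontrol is needed.

Step 1
Reactants: 1 orcinol (5-methylbenzene-1,3-diol)
Product: 2 1-(2,4-dihydroxy-6-methylphenyl)ethan-1-one (orcacetophenone)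
Conditions: ZnCl2 (1.5 equiv), AcOH, 140 °C, 30 min; aq. HCl work-up, recrystallise
Reagents that add atoms: acetic acid, CC(=O)O
Why: Nencki-type Friedel–Crafts C-acylation occurs para to one hydroxyl and ortho to the other (the resorcinol preference), and the minor 2,6-dihydroxy isomer is removed by crystallisation.

Step 2
Reactants: 2 1-(2,4-dihydroxy-6-methylphenyl)ethan-1-one
Product: 3 1-[4-(benzyloxy)-2-hydroxy-6-methylphenyl]ethan-1-one
Conditions: BnBr (1.05 equiv), K2CO3 (1.5 equiv), acetone, reflux, 6 h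
Reagents that add atoms: benzyl bromide, BrCc1ccccc1
Why: Williamson ether synthesis is selective for the 4-hydroxyl because the 2-hydroxyl is hydrogen-bonded to the ketone and much less nucleophilic.

Step 3
Reactants: 3 1-[4-(benzyloxy)-2-hydroxy-6-methylphenyl]ethan-1-one
Product: 4 (E)-1-[4-(benzyloxy)-2-hydroxy-6-methylphenyl]-3-(dimethylamino)prop-2-en-1-one
Conditions: Me2NCH(OMe)2 (3 equiv), toluene, 100 °C, 4 h
Reagents that add atoms: N,N-dimethylformamide dimethyl acetal, COC(OC)N(C)C
Why: Aminomethylenation (enaminone condensation) of the acetyl methyl group with the amide acetal is the standard first stage of chromone synthesis and gives the conjugated E-enaminone.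

Step 4
Reactants: 4 (E)-1-[4-(benzyloxy)-2-hydroxy-6-methylphenyl]-3-(dimethylamino)prop-2-en-1-one
Product: 5 7-(benzyloxy)-5-methyl-4H-chromen-4-one
Conditions: AcOH, 100 °C, 2 h
Reagents that add atoms: none
Why: Acid-promoted 6-endo oxa-Michael addition of the phenol followed by elimination of dimethylamine (enaminone chromone synthesis) closes ring C.

Step 5
Reactants: 6 methyl 2-(3,5-dihydroxyphenyl)acetate
Product: 7 methyl 2-[3,5-bis(benzyloxy)phenyl]acetate
Conditions: BnBr (2.3 equiv), K2CO3 (3 equiv), DMF, 60 °C, 8 h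
Reagents that add atoms: benzyl bromide, BrCc1ccccc1
Why: Williamson ether synthesis of both phenols proceeds cleanly because K2CO3 is too weak to enolise the ester.

Step 6
Reactants: 7 methyl 2-[3,5-bis(benzyloxy)phenyl]acetate
Product: 8 2-[3,5-bis(benzyloxy)phenyl]acetic acid
Conditions: LiOH (3 equiv), THF/H2O, rt; then 1 M HCl
Reagents that add atoms: lithium hydroxide, [Li+].[OH-]
Why: Ester saponification is routine and leaves the benzyl ethers untouched.

Step 7
Reactants: 5 7-(benzyloxy)-5-methyl-4H-chromen-4-one; 8 2-[3,5-bis(benzyloxy)phenyl]acetic acid (1.5 equiv)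
Product: 10 2-{3,5-bis(benzyloxy)-2-[7-(benzyloxy)-5-methyl-4-oxo-4H-chromen-2-yl]phenyl}acetic acid (flavone acid), via flavanone acid 9 (not isolated)
Conditions: Pd(OAc)2 (10 mol %), N-acetylglycine (20 mol %), 1,4-benzoquinone (20 mol %), KHCO3 (0.3 equiv), O2 (1 atm), t-AmylOH, 90 °C, 36 h; then 1 M HCl work-up
Reagents that add atoms: none
Why: Proposed new method: carboxylate-directed dehydrogenative coupling of an arene ortho C–H with the chromone C2–H, in which the carboxylate of 8 binds Pd(OAc)2/N-acetylglycine and undergoes concerted metalation–deprotonation at either of its two equivalent, alkoxy-activated ortho positions to give a six-membered aryl palladacycle of divalent palladium, which inserts the C2=C3 bond of 5 with conjugate-addition polarity (aryl to C2, palladium to C3 as an enolate), protonation then releases racemic flavanone 9, and the same divalent palladium carboxylate re-forms the C3 enolate and undergoes β-hydride elimination to flavone 10 while zerovalent palladium is reoxidised by benzoquinone/O2; the closest known reaction types are carboxylate-directed ortho C–H olefination of phenylacetic acids with acrylates, conjugate addition of aryl–palladium species to chromones, and aerobic palladium-catalysed dehydrogenation of flavanones.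

Step 8
Reactants: 10 2-{3,5-bis(benzyloxy)-2-[7-(benzyloxy)-5-methyl-4-oxo-4H-chromen-2-yl]phenyl}acetic acid
Product: 11 7-(benzyloxy)-2-{2,4-bis(benzyloxy)-6-[2-(1H-imidazol-1-yl)-2-oxoethyl]phenyl}-5-methyl-4H-chromen-4-one (acyl imidazolide)
Conditions: 1,1'-carbonyldiimidazole (1.2 equiv), CH2Cl2, rt, 1 h; cold water wash, dry, concentrate, use crude
Reagents that add atoms: 1,1'-carbonyldiimidazole, O=C(n1ccnc1)n1ccnc1
Why: Carboxylic acid activation as the acyl imidazolide is driven by loss of CO2 and is mild enough for the chromone and the benzyl ethers.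

Step 9
Reactants: 11 acyl imidazolide; 12 2,2,6-trimethyl-4H-1,3-dioxin-4-one (3.5 equiv)
Product: 13 6-(3-{3,5-bis(benzyloxy)-2-[7-(benzyloxy)-5-methyl-4-oxo-4H-chromen-2-yl]phenyl}-2-oxopropyl)-2,2-dimethyl-4H-1,3-dioxin-4-one
Conditions: 12, LiN(SiMe3)2 (3.5 equiv), THF, −78 °C, 45 min; then 11 in THF, −78 → −40 °C; 1 M HCl
Reagents that add atoms: none
Why: Claisen-type γ-C-acylation of the vinylogous lithium dienolate by the acyl imidazolide gives the β-keto dioxinone, the excess dienolate absorbs the acidic product and the liberated imidazole, and any aryl ketene formed by enolisation of 11 is captured by the same dienolate to give the same product.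

Step 10
Reactants: 13 β-keto dioxinone
Product: 15 7-(benzyloxy)-2-{2,4-bis(benzyloxy)-6-[(4-hydroxy-2-oxo-2H-pyran-6-yl)methyl]phenyl}-5-methyl-4H-chromen-4-one, via acylketene 14 (not isolated)
Conditions: toluene (0.02 M), 110 °C, 1 h
Reagents that add atoms: none
Why: Retro-hetero-Diels–Alder loss of acetone from the dioxinone gives an acylketene that is trapped intramolecularly by the enol oxygen of the 1,3-diketone (six-membered lactonisation) to close ring D as the 4-hydroxy-2-pyranone.

Step 11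
Reactants: 15 tri-O-benzyl pyranone
Product: 16 2-{2,4-dihydroxy-6-[(4-hydroxy-2-oxo-2H-pyran-6-yl)methyl]phenyl}-7-hydroxy-5-methyl-4H-chromen-4-one (target)
Conditions: BCl3 (9 equiv), pentamethylbenzene (12 equiv), CH2Cl2, −78 → −40 °C; then H2O
Reagents that add atoms: none
Why: Lewis-acid debenzylation of aryl benzyl ethers with BCl3 and a non-basic cation scavenger works at low temperature, leaves pyranone and chromone intact, and stops benzyl cations from alkylating the electron-rich ring B.

**Compound list**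
1 | orcinol (5-methylbenzene-1,3-diol) | Cc1cc(O)cc(O)c1 | starting material
2 | 1-(2,4-dihydroxy-6-methylphenyl)ethan-1-one | CC(=O)c1c(C)cc(O)cc1O | intermediate
3 | 1-[4-(benzyloxy)-2-hydroxy-6-methylphenyl]ethan-1-one | CC(=O)c1c(C)cc(OCc2ccccc2)cc1O | intermediate
4 | (E)-1-[4-(benzyloxy)-2-hydroxy-6-methylphenyl]-3-(dimethylamino)prop-2-en-1-one | CN(C)/C=C/C(=O)c1c(C)cc(OCc2ccccc2)cc1O | intermediate
5 | 7-(benzyloxy)-5-methyl-4H-chromen-4-one | Cc1cc(OCc2ccccc2)cc2occc(=O)c12 | intermediate
6 | methyl 2-(3,5-dihydroxyphenyl)acetate | COC(=O)Cc1cc(O)cc(O)c1 | starting material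
7 | methyl 2-[3,5-bis(benzyloxy)phenyl]acetate | COC(=O)Cc1cc(OCc2ccccc2)cc(OCc2ccccc2)c1 | intermediate
8 | 2-[3,5-bis(benzyloxy)phenyl]acetic acid | OC(=O)Cc1cc(OCc2ccccc2)cc(OCc2ccccc2)c1 | intermediate
9 | racemic 2-{3,5-bis(benzyloxy)-2-[7-(benzyloxy)-5-methyl-4-oxochroman-2-yl]phenyl}acetic acid (flavanone acid) | Cc1cc(OCc2ccccc2)cc2OC(c3c(OCc4ccccc4)cc(OCc4ccccc4)cc3CC(=O)O)CC(=O)c12 | intermediate (not isolated)
10 | 2-{3,5-bis(benzyloxy)-2-[7-(benzyloxy)-5-methyl-4-oxo-4H-chromen-2-yl]phenyl}acetic acid (flavone acid) | Cc1cc(OCc2ccccc2)cc2oc(-c3c(OCc4ccccc4)cc(OCc4ccccc4)cc3CC(=O)O)cc(=O)c12 | intermediate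
11 | 7-(benzyloxy)-2-{2,4-bis(benzyloxy)-6-[2-(1H-imidazol-1-yl)-2-oxoethyl]phenyl}-5-methyl-4H-chromen-4-one (acyl imidazolide) | Cc1cc(OCc2ccccc2)cc2oc(-c3c(OCc4ccccc4)cc(OCc4ccccc4)cc3CC(=O)n5ccnc5)cc(=O)c12 | intermediate
12 | 2,2,6-trimethyl-4H-1,3-dioxin-4-one | CC1=CC(=O)OC(C)(C)O1 | starting material
13 | 6-(3-{3,5-bis(benzyloxy)-2-[7-(benzyloxy)-5-methyl-4-oxo-4H-chromen-2-yl]phenyl}-2-oxopropyl)-2,2-dimethyl-4H-1,3-dioxin-4-one | Cc1cc(OCc2ccccc2)cc2oc(-c3c(OCc4ccccc4)cc(OCc4ccccc4)cc3CC(=O)CC5=CC(=O)OC(C)(C)O5)cc(=O)c12 | intermediate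
14 | 6-{3,5-bis(benzyloxy)-2-[7-(benzyloxy)-5-methyl-4-oxo-4H-chromen-2-yl]phenyl}hex-1-ene-1,3,5-trione (acylketene) | Cc1cc(OCc2ccccc2)cc2oc(-c3c(OCc4ccccc4)cc(OCc4ccccc4)cc3CC(=O)CC(=O)C=C=O)cc(=O)c12 | intermediate (not isolated)
15 | 7-(benzyloxy)-2-{2,4-bis(benzyloxy)-6-[(4-hydroxy-2-oxo-2H-pyran-6-yl)methyl]phenyl}-5-methyl-4H-chromen-4-one | Cc1cc(OCc2ccccc2)cc2oc(-c3c(OCc4ccccc4)cc(OCc4ccccc4)cc3Cc5cc(O)cc(=O)o5)cc(=O)c12 | intermediate
16 | 2-{2,4-dihydroxy-6-[(4-hydroxy-2-oxo-2H-pyran-6-yl)methyl]phenyl}-7-hydroxy-5-methyl-4H-chromen-4-one | Cc1cc(O)cc2oc(-c3c(O)cc(O)cc3Cc3cc(O)cc(=O)o3)cc(=O)c12 | target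

**Step count and risks**
Total: 11 steps. Longest linear sequence: 9 steps (steps 1–4, then 7–11, from orcinol); the ring B branch (steps 5–6) joins at step 7.

The three steps most likely to fail:

Step 7 (the proposed new coupling). The hindered aryl palladacycle may insert the chromone too slowly. Chromone homocoupling, C3 functionalisation or a second arylation of 8 could compete. The fallback uses known chemistry, sets out from ester 7 (with acetophenone 3 as the ring A partner in place of chromone 5) and comes back at 10. Vilsmeier–Haack formylation of 7 (POCl3, DMF, 0 → 70 °C; aq. NaOAc) goes next to the side chain and gives methyl 2-[3,5-bis(benzyloxy)-2-formylphenyl]acetate F1. Claisen–Schmidt condensation of this aldehyde with 3 (KOH, EtOH/H2O, rt, 48 h; then HCl) also saponifies the ester and gives the chalcone acid (E)-2-[3,5-bis(benzyloxy)-2-{3-[4-(benzyloxy)-2-hydroxy-6-methylphenyl]-3-oxoprop-1-en-1-yl}phenyl]acetic acid F2. Oxidative cyclisation (I2 10 mol %, DMSO, 130 °C) then closes ring C and delivers 10.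

Step 9 (Claisen acylation). The acyl imidazolide is enolisable and carries a base-sensitive flavone, so the strongly basic dienolate may give low conversion or side products. The fallback avoids strong base, sets out from acid 10 and comes back at 15, bypassing 11, 13 and 14. Oxalyl chloride with catalytic DMF in CH2Cl2 gives the acid chloride 2-{3,5-bis(benzyloxy)-2-[7-(benzyloxy)-5-methyl-4-oxo-4H-chromen-2-yl]phenyl}acetyl chloride F3. Mukaiyama-type acylation of 1-methoxy-1,3-bis(trimethylsilyloxy)buta-1,3-diene at its terminal carbon (CH2Cl2, −78 °C → rt; aqueous work-up) gives methyl 6-{3,5-bis(benzyloxy)-2-[7-(benzyloxy)-5-methyl-4-oxo-4H-chromen-2-yl]phenyl}-3,5-dioxohexanoate F4. Lactonisation with DBU (toluene, 80 °C) gives pyranone 15.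

Step 11 (global debenzylation). Three ethers must be cleaved on the most polar, Lewis-basic compound of the route, and incomplete cleavage or C-benzylation of ring B is possible. The fallback reorders the end game, sets out from 13 and comes back at 16. Hydrogenolysis of 13 (H2 1 atm, Pd/C (palladium metal on carbon), EtOAc/THF, rt) is done before any pyranone alkene exists and gives the triphenol 6-(3-{3,5-dihydroxy-2-[7-hydroxy-5-methyl-4-oxo-4H-chromen-2-yl]phenyl}-2-oxopropyl)-2,2-dimethyl-4H-1,3-dioxin-4-one F5. Reagent-free thermolysis at high dilution (toluene/1,4-dioxane, 0.005 M, 105 °C) passes through the acylketene 6-{3,5-dihydroxy-2-[7-hydroxy-5-methyl-4-oxo-4H-chromen-2-yl]phenyl}hex-1-ene-1,3,5-trione F6, which lactonises intramolecularly to 16.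

**Further compounds**
F1 | step 7 | methyl 2-[3,5-bis(benzyloxy)-2-formylphenyl]acetate | COC(=O)Cc1cc(OCc2ccccc2)cc(OCc2ccccc2)c1C=O
F2 | step 7 | (E)-2-[3,5-bis(benzyloxy)-2-{3-[4-(benzyloxy)-2-hydroxy-6-methylphenyl]-3-oxoprop-1-en-1-yl}phenyl]acetic acid | OC(=O)Cc1cc(OCc2ccccc2)cc(OCc2ccccc2)c1/C=C/C(=O)c1c(C)cc(OCc2ccccc2)cc1O
F3 | step 9 | 2-{3,5-bis(benzyloxy)-2-[7-(benzyloxy)-5-methyl-4-oxo-4H-chromen-2-yl]phenyl}acetyl chloride | Cc1cc(OCc2ccccc2)cc2oc(-c3c(OCc4ccccc4)cc(OCc4ccccc4)cc3CC(=O)Cl)cc(=O)c12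
F4 | step 9 | methyl 6-{3,5-bis(benzyloxy)-2-[7-(benzyloxy)-5-methyl-4-oxo-4H-chromen-2-yl]phenyl}-3,5-dioxohexanoate | Cc1cc(OCc2ccccc2)cc2oc(-c3c(OCc4ccccc4)cc(OCc4ccccc4)cc3CC(=O)CC(=O)CC(=O)OC)cc(=O)c12
F5 | step 11 | 6-(3-{3,5-dihydroxy-2-[7-hydroxy-5-methyl-4-oxo-4H-chromen-2-yl]phenyl}-2-oxopropyl)-2,2-dimethyl-4H-1,3-dioxin-4-one | Cc1cc(O)cc2oc(-c3c(O)cc(O)cc3CC(=O)CC4=CC(=O)OC(C)(C)O4)cc(=O)c12
F6 | step 11 | 6-{3,5-dihydroxy-2-[7-hydroxy-5-methyl-4-oxo-4H-chromen-2-yl]phenyl}hex-1-ene-1,3,5-trione | Cc1cc(O)cc2oc(-c3c(O)cc(O)cc3CC(=O)CC(=O)C=C=O)cc(=O)c12
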